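## Structural features

The target is a germacranolide: a ten-membered carbocycle C1–C10 with a γ-lactone fused trans across C6–C7 (ring oxygen on C6, C11(=C13)–C12 on C7), a tiglate on O8 and a free hydroxyl on C5. Four stereocentres stand in a row, C5 (S), C6 (S), C7 (R) and C8 (R); with H7 drawn α, O5 is β, O6 is α and O8 is β, so O5/O6 are trans on the ring and the ester is cis to the C7 branch. The other half of the ring is a cross-conjugated dienone, C10(CH3)=C1–C2(=O)–C3=C4(CH3), with both trisubstituted alkenes Z in the ring sense (C9/C2 cis, C2/C5 cis). Fragile groups are the α-methylene lactone and the dienone (Michael acceptors), the tiglate, the allylic C5 carbinol next to the lactone oxygen, and the doubly allylic C2 position. The real difficulty is the medium ring: closing ten atoms that contain two Z trisubstituted alkenes is entropically and enthalpically poor and gives no built-in control of alkene geometry. The key step uses the eudesmane hidden in the germacrane: a bond between C5 and C10 folds the ring into a cis-decalin whose ring B (C5–C10) is the six-membered ring of (R)-carvone, with C7 and its branch C11–C13 already in place, and whose ring A (C1–C5, C10) contains the Z C3=C4 alkene. Heterolysis of that bond, pushed by an alkoxide on C5 and pulled by a leaving group on C1, returns the ten-membered ring and converts the cis ring fusion into the Z C1=C10 alkene.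

## Logic of the disconnections

40 ⇒ 39 ⇒ 37. The C2 carbonyl is taken back to a carbinol (C2=O to C2–H/O–H) and the C11=C13 bond to C11–Se plus C13–H. These two Michael acceptors are tolerated by nothing else in the route, so they are removed first. The gain is 37, which has no electrophilic alkene. The forward demand is an oxidant that takes the doubly allylic C2 carbinol and spares the allylic C5 carbinol, and a syn elimination that runs toward C13.

37 ⇒ 36 ⇒ 35 ⇒ 32 + 33. The O2–Si bond, the C5–H bond and the O8–acyl bond are cut in this order. The ester is thus formed when O8 is the only hydroxyl present, because C5 is still a ketone in 32. This removes any O5/O8 differentiation. The forward demand is hydride delivery to C5 anti to the C6–O bond (5S) without touching the enoate or the lactone.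

32 ⇒ 31 ⇒ 29 (key). The C5 carbonyl carbon is rejoined to C10 and C1 takes back a sulfonate: the C1=C10 and C5=O π bonds are traded for the C5–C10 σ bond and the C1–O bond. The medium ring collapses to a cis-decalin, and the Z alkene becomes a ring-fusion relationship that is set by ordinary six-membered-ring chemistry. The forward demand is an antiperiplanar O–C5–C10–C1–O array with C9 axial on ring A.

29 ⇒ 28 ⇒ 26. The O1–S and C11–Se bonds are cut. Selenium is placed before the ring is opened, so that no strong base is needed afterwards. The forward demands are sulfonylation of the secondary O1 only and enolate chemistry in the presence of two free hydroxyls.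

26 ⇒ 24 ⇒ 22. The lactone O6–C12 bond and the C12–O bonds are cut back to an isopropenyl group and a free 6-hydroxyl. The gain is that C11–C13 is simply the side chain of 1. The forward demands are hydroboration of the 1,1-disubstituted alkene only and oxidation of the primary alcohol only.

22 ⇒ 21. The C4–C5 bond of ring A is cut between an alkenyl iodide and the ring-B ketone. The Z C3=C4 geometry is then carried by an acyclic iodide. The forward demand is attack on the ketone face that gives the cis fusion (5β-OH).

21 ⇒ 12 + 18. The C1–C10 bond (with the C9–H bond) is cut, which separates the C1–C4 unit from ring B at the quaternary carbon. The forward demand is a regiodefined tetrasubstituted enolate that reacts on its α face and sets C1 relative to C10 and C2.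

12 ⇒ 9 ⇒ 8 ⇒ 6 ⇒ 1. The C6–O and C8–O bonds are cut. Both oxygens go back to enol(ate) chemistry of 1: C6 through the cross-conjugated enolate, C8 through the extended one. The forward demand is 6α (trans to C7) but 8β (cis to C7), so C8 needs one inversion.

18 ⇒ 17 ⇒ 16 ⇒ 15 ⇒ 14 ⇒ 13. The C3=C4 bond is cut by olefination of the formyl group of 13, and C1 is set to the aldehyde level at the end. The forward demands are Z geometry of the iodoalkene and no loss of configuration at C2.

## Other disconnections considered

Alternative 1: The cut is the C5=C6 bond of a precursor that has C5 and C6 at alkene level. In the forward sense the second-generation Grubbs catalyst would join the vinyl group on C7 of tetraene A1 with the terminal alkene on C4, giving trienone A2 and ethylene. The C5=C6 alkene would then be epoxidised and opened at C6 by the C12 carboxylate.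
- In its favour: the acrylate carbon set is carried intact, and anti opening of a cis epoxide gives the required trans O5/O6 pair.
- Equal or better: on step economy it is better than the chosen plan (no selenium step and no late C2 oxidation).
- Against it, structure: A1 is an acyclic Z,Z cross-conjugated dienone free to isomerise, and C7/C8 must come from acyclic stereocontrol and not from the chiral pool.
- Against it, mechanism: metathesis must close a strained ten-membered ring through a conjugated, electron-poor diene terminus, and nothing enforces the Z geometry of the new alkene. The later epoxidation must pick one alkene out of five and one face of it.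
- Comparison: the chosen plan makes the ring by breaking a bond, which is stereospecific and carries no ring-closure entropy penalty.

Alternative 2: The cut is C2–C3, with C2–C7 re-formed. Cyclohexenone A3 carries the C3–C6 chain on a quaternary C7. Bu3SnH with AIBN would turn the C3 iodide into a vinyl radical that adds to the C2 carbonyl; the alkoxy radical would then cleave C2–C7 to give the ten-membered dienone A4.
- In its favour: four atoms are inserted in one step, and the Z C1=C10 alkene is pre-set inside a six-membered ring.
- Equal or better: it forms the C2 ketone directly, so the chemoselective C2 oxidation of the chosen plan is not needed.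
- Against it, mechanism: addition of a vinyl radical to a ketone carbonyl is reversible and competes with hydrogen transfer. C7 becomes a radical, so its configuration is decided by hydrogen delivery to a flexible ring.
- Against it, structure: A3 needs a quaternary stereocentre that is then destroyed.
- Against it, step economy: the acetate arm, the acetonide and the benzyl-type ether still need lactonisation, methylenation and an ester exchange, so it is no shorter.
- Comparison: in the chosen plan C7 comes untouched from carvone.

Alternative 3: The cuts are C1–C2 and C2–C3, with C2 supplied by carbon monoxide. Pd2(dba)3 with AsPh3 (zerovalent palladium) under CO would insert into the C1–I bond of A5, take up CO and couple with the C3 stannane to close the ring as A6, the C5 silyl ether of the target.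
- In its favour: the endgame is the shortest (one deprotection), with the lactone, tiglate and all four stereocentres already present.
- Equal or better: it is the equal of the chosen plan in delivering both Z alkenes, since both couplings retain geometry, and better in convergence.
- Against it, mechanism: it is a true ten-membered ring closure. Direct (non-carbonylative) coupling to a nine-membered diene, protodestannylation and insertion into the methylene lactone all compete.
- Against it, structure: A5 needs four contiguous stereocentres set on an open chain and two Z trisubstituted alkenyl metal/halide termini.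
- Comparison: the chosen plan avoids any medium-ring closure.

Key step: step 16

Remarks on the chemistry:
- Locants C1–C15 are those of the target ring in all compounds; β is the face of the C7–C11 bond and of the C10 methyl group, α the face of H7.
- An aldehyde made from (R)-glyceraldehyde acetonide by olefination of its formyl group and oxidation of its CH2O end is 2S. C2 is therefore S (α, cis to O1) in 20–30 and R (α) in 31, 32 and 35–39; a 2β centre would need the enantiomeric acetonide and an anti-Felkin aldol. C2 ends as a ketone, so the target is unaffected.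
- C11 of the fragmentation substrate carries CH3 and SePh and no hydrogen. No enolisation is then needed after ring opening, and O8 can be acylated while C5 is still a ketone.
- Compounds 23–26 are mixtures at C11 (25 also at C12); this is without consequence because C11 becomes quaternary in 28 and sp2 in 39.

## Route

Step 1
Reactants: 1 (R)-carvone
Product: 6 trans-4-hydroxycarvone (8α-OH), via potassium dienolate 2 (not isolated), via silyl dienol ether 3 (not isolated), via endoperoxide 4 (not isolated), via hydroperoxide 5 (not isolated)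
Conditions: KOtBu, THF, 0 °C; TMSCl, −78 to 0 °C; O2, hν, tetraphenylporphyrin (cat.), CH2Cl2, −78 °C; MeOH, PPTS (cat.); PPh3, 0 °C
Reagents that add atoms: oxygen, O=O
Why: Alkoxide conditions are equilibrating, so the fully conjugated dienolate 2 is silylated on oxygen to the s-cis 1-silyloxy-1,3-diene 3; singlet oxygen adds to it in a [4+2] cycloaddition across C5/C8 anti to the C7 isopropenyl group, the peroxy ketal 4 opens to 5 and PPh3 reduces the hydroperoxide (photooxygenation of a 1-oxygenated cyclohexa-1,3-diene, a vinylogous γ-hydroxylation). The new C8 centre is therefore trans to C7 (8α).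

Step 2
Reactants: 6 trans-4-hydroxycarvone
Product: 8 cis-4-hydroxycarvone (8β-OH), via 4-nitrobenzoate 7 (not isolated)
Conditions: 4-O2NC6H4CO2H, PPh3, DIAD, THF, 0 °C to rt; then K2CO3, MeOH, 0 °C
Reagents that add atoms: 4-nitrobenzoic acid, OC(=O)c1ccc(cc1)[N+](=O)[O-]
Why: Mitsunobu inversion: the activated allylic C8–O bond is displaced by the carboxylate with inversion (8α to 8β, cis to C7) and mild methanolysis frees the alcohol; the fully substituted C10 blocks the allylic-transposition pathway and the C7–H is syn to the leaving group, so anti elimination is not available.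

Step 3
Reactants: 8 cis-4-hydroxycarvone
Product: 9 cis-4-(triethylsilyloxy)carvone
Conditions: TESCl, imidazole, DMF, 0 °C
Reagents that add atoms: chlorotriethylsilane, CC[Si](Cl)(CC)CC
Why: Standard silylation of a secondary allylic alcohol; the triethylsilyl group is chosen because it must later be removed in the presence of the C2 tert-butyldimethylsilyl ether.

Step 4
Reactants: 9 cis-4-(triethylsilyloxy)carvone
Product: 12 6α-(trimethylsilyloxy)-8β-(triethylsilyloxy) enone, via lithium dienolate 10 (not isolated), via silyl dienol ether 11 (not isolated)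
Conditions: LiN(iPr)2, THF, −78 °C; TMSCl; then mCPBA, NaHCO3, CH2Cl2, −20 °C
Reagents that add atoms: chlorotrimethylsilane, C[Si](C)(C)Cl; 3-chloroperbenzoic acid, OOC(=O)c1cccc(Cl)c1
Why: Kinetic deprotonation at C6 gives the cross-conjugated dienolate, trapped as 2-silyloxydiene 11; Rubottom oxidation then epoxidises the enol ether double bond anti to the C7 isopropenyl and C8 silyloxy groups, and 1,4-silyl migration gives the 6α-silyloxy ketone (trans to C7).

Step 5
Reactants: 13 (R)-glyceraldehyde acetonide
Product: 14 (S)-4-[(Z)-2-iodoprop-1-en-1-yl]-2,2-dimethyl-1,3-dioxolane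
Conditions: EtPPh3I, n-BuLi, THF; I2, −78 °C; NaN(SiMe3)2; then 13, −78 to −20 °C
Reagents that add atoms: ethyltriphenylphosphonium iodide, CC[P+](c1ccccc1)(c1ccccc1)c1ccccc1.[I-]; iodine, II
Why: Stork–Zhao olefination with the α-iodoethylidene ylide gives the (Z)-2-iodoalk-2-ene (C2 and iodine cis) under kinetic low-temperature control; the α-stereocentre is not enolised at −78 °C (its descriptor changes from R to S only because the ranking of its carbon substituents changes).

Step 6
Reactants: 14 alkenyl iodide acetonide
Product: 15 (2S,3Z)-4-iodopent-3-ene-1,2-diol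
Conditions: AcOH/H2O 4:1, 40 °C
Reagents that add atoms: none
Why: Acid hydrolysis of the isopropylidene acetal; the alkenyl iodide is inert to aqueous acetic acid.

Step 7
Reactants: 15 diol
Product: 16 (2S,3Z)-1,2-bis(tert-butyldimethylsilyloxy)-4-iodopent-3-ene
Conditions: TBSCl, imidazole, DMF, rt
Reagents that add atoms: tert-butylchlorodimethylsilane, CC(C)(C)[Si](C)(C)Cl
Why: Exhaustive silylation of a primary and a secondary alcohol.

Step 8
Reactants: 16 bis-silyl ether
Product: 17 (2S,3Z)-2-(tert-butyldimethylsilyloxy)-4-iodopent-3-en-1-ol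
Conditions: HF·pyridine, pyridine, THF, 0 °C
Reagents that add atoms: none
Why: Sterically controlled mono-desilylation; the primary silyl ether is cleaved much faster than the secondary one.

Step 9
Reactants: 17 primary alcohol
Product: 18 (2S,3Z)-2-(tert-butyldimethylsilyloxy)-4-iodopent-3-enal
Conditions: Dess–Martin periodinane, NaHCO3, CH2Cl2, 0 °C; used at once
Reagents that add atoms: none
Why: Dess–Martin oxidation under buffered, amine-free conditions avoids enolisation of the α-silyloxy β,γ-unsaturated aldehyde, which would racemise C2 or move the alkene into conjugation.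

Step 10
Reactants: 12 enone; 18 aldehyde
Product: 21 aldol keto diol (1α-OH, 2α-OTBS, 6α-OH, 8β-OTES, 10β-CH3), via lithium enolate 19 (not isolated), via O6-trimethylsilyl aldol 20 (not isolated)
Conditions: LiBH(s-Bu)3, THF, −78 °C; 18, −78 °C; AcOH; then citric acid, MeOH, 0 °C
Reagents that add atoms: none
Why: Reductive aldol: 1,4-hydride addition to C9 gives the regiodefined tetrasubstituted enolate 19, which adds to 18 through a Zimmerman–Traxler chair. C10 is set because both half-chairs of 19 expose the α face (the β face carries the axial C8 silyloxy group in one and the axial isopropenyl group in the other), so C1 bonds α and the methyl stays β; C1 is set by the equatorial aldehyde substituent in the chair and by attack anti to the C2–O bond (Felkin–Anh, matched for the 2S aldehyde), which give 1α-OH. Acidic methanol then removes only the trimethylsilyl group; the short time at −78 °C with a lithium counter-ion is meant to prevent retro-aldol and 1,2-silyl shift.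

Step 11
Reactants: 21 aldol keto diol
Product: 22 cis-decalin triol (5β-OH)
Conditions: CrCl2, NiCl2 (cat.), DMF, rt
Reagents that add atoms: none
Why: Nozaki–Hiyama–Kishi reaction: zerovalent nickel inserts into the C4–I bond with retention of the Z geometry, the alkenyl group passes to trivalent chromium and adds to the C5 ketone (six-membered ring A), which is activated by the α-hydroxyl. C4 reaches the carbonyl on the α face where the C1 tether stands (axial attack; the equatorial path runs into the axial C10 methyl), so the fusion is cis and O5 is β.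

Step 12
Reactants: 22 cis-decalin triol
Product: 24 tetraol (C12–OH, C11 epimers), via B-alkyl-9-BBN adduct 23 (not isolated)
Conditions: 9-BBN, THF, 0 °C to rt; then NaOH, H2O2, 0 °C
Reagents that add atoms: hydrogen peroxide, OO
Why: Hydroboration–oxidation: 9-BBN adds anti-Markovnikov to the 1,1-disubstituted alkene far faster than to the hindered trisubstituted C3=C4; O-borinates formed at the free hydroxyls are hydrolysed in the oxidative work-up.

Step 13
Reactants: 24 tetraol
Product: 26 lactone diol (trans-fused 6α,12-olide, C11 epimers), via lactol 25 (not isolated)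
Conditions: TEMPO (cat.), PhI(OAc)2, CH2Cl2, rt
Reagents that add atoms: none
Why: Oxoammonium oxidation is selective for the primary alcohol; the aldehyde is captured by the 6α-hydroxyl as a five-membered lactol, which is oxidised again to the diequatorial trans γ-lactone. O8 is silylated, and O5 (equatorial and 1,3 to C7) cannot reach C12.

Step 14
Reactants: 26 lactone diol
Product: 28 selenide diol (11α-SePh, 11β-CH3), via trilithium enolate dialkoxide 27 (not isolated)
Conditions: LiN(iPr)2 (3.3 equiv), THF, −78 °C; PhSeBr, −78 °C
Reagents that add atoms: benzeneselenenyl bromide, Br[Se]c1ccccc1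
Why: Selenenylation of a lactone enolate with the two hydroxyls held as lithium alkoxides; the electrophile enters C11 anti to the C7–C8 bond and the axial 8β-silyloxy group, and both C11 epimers of 26 converge on one enolate. The low temperature keeps the C2 silyl group from shifting to O1.

Step 15
Reactants: 28 selenide diol
Product: 29 mesylate (C1α-OMs, free 5β-OH)
Conditions: MsCl, Et3N, DMAP (cat.), CH2Cl2, −10 °C
Reagents that add atoms: methanesulfonyl chloride, CS(=O)(=O)Cl
Why: Sulfonylation of the only secondary hydroxyl; the tertiary C5 hydroxyl does not react, and triethylamine is too weak a base to start fragmentation.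

Step 16
Reactants: 29 mesylate
Product: 31 (1(10)Z,3Z)-cyclodecadienone lactone (C5 ketone), via potassium alkoxide 30 (not isolated)
Conditions: KOtBu (1.1 equiv), THF, −20 to 0 °C; pH 7 buffer
Reagents that add atoms: none
Why: KOtBu deprotonates the tertiary C5 hydroxyl to give 30, in which the O–C5, C5–C10 and C1–OMs bonds are antiperiplanar; an oxygen lone pair feeds σ*(C5–C10) as that bond feeds σ*(C1–O), so C5=O, C1=C10 and mesylate form in one concerted step (Grob fragmentation). The closest known reaction type is the base-induced fragmentation of decalin-1,3-diol monosulfonates to cyclodecenones. No ring is closed by bond formation: the ten-membered ring appears because the zero-atom bridge C5–C10 of the bicyclo[4.4.0] system is cleaved, that is, a ring expansion by fragmentation. No stereocentre is created; C1, C5 and C10 become sp2, and C2, C6, C7, C8 and C11 are not touched. The selectivity needed is Z geometry at C1=C10: the trans lactone freezes the ring-B chair in which C9 is axial on ring A and gauche to C2 while the C10 methyl is anti to C2, and the equatorial mesylate allows only this antiperiplanar array, so C2 and C9 end cis (a trans fusion would give E). Side reactions are held back by the substrate: the equatorial mesylate has no anti hydrogen for elimination, O5 cannot reach the back of C1 to form an oxetane, and the quaternary C11 cannot enolise. The axial 2α-silyloxy group is 1,3 to C9 and may twist ring A slightly, but the antiperiplanar array tolerates this and the strain is released as the ring opens. The base is consumed as potassium mesylate, which limits enolisation of the product at C6 and C2.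

Step 17
Reactants: 31 cyclodecadienone lactone
Product: 32 C8 alcohol (8β-OH)
Conditions: PPTS, MeOH/CH2Cl2, 0 °C
Reagents that add atoms: none
Why: Acid-catalysed methanolysis removes the triethylsilyl ether much faster than the tert-butyldimethylsilyl ether; the trans lactone prevents a transannular hemiketal between O8 and C5.

Step 18
Reactants: 32 C8 alcohol; 33 tiglic acid
Product: 35 tiglate ketone, via mixed anhydride 34 (not isolated)
Conditions: 33, 2,4,6-Cl3C6H2COCl, Et3N, toluene, rt; then 32, DMAP, 0 °C to rt
Reagents that add atoms: none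
Why: Yamaguchi esterification of the only free hydroxyl; the E geometry of the tiglate is the stable one and is retained.

Step 19
Reactants: 35 tiglate ketone
Product: 36 C5 alcohol (5β-OH, 5S)
Conditions: NaBH4, CeCl3·7H2O, MeOH/THF, −78 °C
Reagents that add atoms: none
Why: Luche reduction: cerium-activated 1,2-addition to the enone carbonyl, which is faster than attack on the enoate or lactone. Hydride should add anti to the C6–O bond from the outer face of the ring (Felkin–Anh, no chelation by the acyloxy oxygen), giving O5 β, trans to O6 on the ring.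

Step 20
Reactants: 36 C5 alcohol
Product: 37 diol (2-OH, 5-OH)
Conditions: HF·pyridine, pyridine, THF, 0 °C to rt
Reagents that add atoms: none
Why: Buffered fluoride cleavage of the secondary silyl ether; the excess pyridine keeps the doubly allylic alcohol from ionising.

Step 21
Reactants: 37 diol
Product: 39 α-methylene lactone diol, via selenoxide 38 (not isolated)
Conditions: NaIO4, NaHCO3, THF/MeOH/H2O, 0 °C to rt
Reagents that add atoms: none
Why: Selenide oxidation and selenoxide syn elimination: a hydrogen of the freely rotating C13 methyl is taken, while the ring C7–H is held out of the C–Se plane by the trans lactone fusion; exocyclic elimination is the known outcome for 11-methyl-11-phenylseleno trans-fused 6,12-olides. Periodate avoids the peracid-type epoxidant that hydrogen peroxide forms with the selenium by-product.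

Step 22
Reactants: 39 α-methylene lactone diol
Product: 40 target
Conditions: MnO2, CH2Cl2, 0 °C
Reagents that add atoms: none
Why: MnO2 oxidation of the doubly allylic C2 carbinol to the cross-conjugated dienone; the C5 carbinol is only singly allylic, flanked by the C4 methyl and deactivated by the acyloxy group on C6, so it should react much more slowly.

## Compound list

1 | (R)-carvone, (5R)-2-methyl-5-(prop-1-en-2-yl)cyclohex-2-en-1-one | CC(=C)[C@@H]1CC=C(C)C(=O)C1 | starting material
2 | potassium (5S)-2-methyl-5-(prop-1-en-2-yl)cyclohexa-1,3-dien-1-olate (extended dienolate of 1) | [K+].[O-]C1=C(C)C=C[C@@H](C(C)=C)C1 | intermediate (not isolated)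
3 | trimethyl{[(5S)-2-methyl-5-(prop-1-en-2-yl)cyclohexa-1,3-dien-1-yl]oxy}silane | C[Si](C)(C)OC1=C(C)C=C[C@@H](C(C)=C)C1 | intermediate (not isolated)
4 | 6-methyl-8-(prop-1-en-2-yl)-1-(trimethylsilyloxy)-2,3-dioxabicyclo[2.2.2]oct-5-ene, peroxide bridge anti to the isopropenyl group | C[Si](C)(C)O[C@@]12OO[C@@H](C=C1C)[C@@H](C(C)=C)C2 | intermediate (not isolated)
5 | (4S,5R)-4-hydroperoxy-2-methyl-5-(prop-1-en-2-yl)cyclohex-2-en-1-one | O=C1C(C)=C[C@H](OO)[C@@H](C(C)=C)C1 | intermediate (not isolated)
6 | (4S,5R)-4-hydroxy-2-methyl-5-(prop-1-en-2-yl)cyclohex-2-en-1-one (trans-4-hydroxycarvone, 8α-OH) | O=C1C(C)=C[C@H](O)[C@@H](C(C)=C)C1 | intermediate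
7 | 4-nitrobenzoate of (4R,5R)-4-hydroxy-2-methyl-5-(prop-1-en-2-yl)cyclohex-2-en-1-one | O=C1C(C)=C[C@@H](OC(=O)c2ccc(cc2)[N+](=O)[O-])[C@@H](C(C)=C)C1 | intermediate (not isolated)
8 | (4R,5R)-4-hydroxy-2-methyl-5-(prop-1-en-2-yl)cyclohex-2-en-1-one (cis-4-hydroxycarvone, 8β-OH) | O=C1C(C)=C[C@@H](O)[C@@H](C(C)=C)C1 | intermediate
9 | (4R,5R)-2-methyl-5-(prop-1-en-2-yl)-4-(triethylsilyloxy)cyclohex-2-en-1-one | O=C1C(C)=C[C@@H](O[Si](CC)(CC)CC)[C@@H](C(C)=C)C1 | intermediate
10 | lithium cross-conjugated dienolate of 9 (C5–O−, C5=C6) | [Li+].[O-]C1=C[C@H](C(C)=C)[C@H](O[Si](CC)(CC)CC)C=C1C | intermediate (not isolated)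
11 | cross-conjugated trimethylsilyl dienol ether of 9 (C5–OSiMe3, C5=C6, C9=C10) | C[Si](C)(C)OC1=C[C@H](C(C)=C)[C@H](O[Si](CC)(CC)CC)C=C1C | intermediate (not isolated)
12 | (4R,5R,6S)-2-methyl-5-(prop-1-en-2-yl)-4-(triethylsilyloxy)-6-(trimethylsilyloxy)cyclohex-2-en-1-one (6α-OTMS, 8β-OTES) | O=C1[C@@H](O[Si](C)(C)C)[C@H](C(C)=C)[C@H](O[Si](CC)(CC)CC)C=C1C | intermediate
13 | (R)-2,2-dimethyl-1,3-dioxolane-4-carbaldehyde | CC1(C)OC[C@H](C=O)O1 | starting material
14 | (S)-4-[(Z)-2-iodoprop-1-en-1-yl]-2,2-dimethyl-1,3-dioxolane | CC1(C)OC[C@H](/C=C(/C)I)O1 | intermediate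
15 | (2S,3Z)-4-iodopent-3-ene-1,2-diol | OC[C@H](/C=C(/C)I)O | intermediate
16 | (2S,3Z)-1,2-bis(tert-butyldimethylsilyloxy)-4-iodopent-3-ene | CC(C)(C)[Si](C)(C)OC[C@H](/C=C(/C)I)O[Si](C)(C)C(C)(C)C | intermediate
17 | (2S,3Z)-2-(tert-butyldimethylsilyloxy)-4-iodopent-3-en-1-ol | OC[C@H](/C=C(/C)I)O[Si](C)(C)C(C)(C)C | intermediate
18 | (2S,3Z)-2-(tert-butyldimethylsilyloxy)-4-iodopent-3-enal | O=C[C@H](/C=C(/C)I)O[Si](C)(C)C(C)(C)C | intermediate
19 | lithium enolate from 12 (C5–O−, C5=C10; 6α-OTMS, 7β-isopropenyl, 8β-OTES) | [Li+].[O-]C1=C(C)C[C@@H](O[Si](CC)(CC)CC)[C@@H](C(C)=C)[C@@H]1O[Si](C)(C)C | intermediate (not isolated)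
20 | aldol adduct with O6–SiMe3: C5 ketone, 10β-CH3, C10 side chain C1(α-OH)–C2(α-OTBS)–C3=C4(I)CH3 (Z), 6α-OTMS, 7β-isopropenyl, 8β-OTES | O=C1[C@@H](O[Si](C)(C)C)[C@H](C(C)=C)[C@H](O[Si](CC)(CC)CC)C[C@@]1(C)[C@@H](O)[C@@H](O[Si](C)(C)C(C)(C)C)/C=C(/C)I | intermediate (not isolated)
21 | aldol keto diol: as 20 with free 6α-OH | O=C1[C@@H](O)[C@H](C(C)=C)[C@H](O[Si](CC)(CC)CC)C[C@@]1(C)[C@@H](O)[C@@H](O[Si](C)(C)C(C)(C)C)/C=C(/C)I | intermediate
22 | cis-fused eudesma-3,11-diene-1α,5β,6α-triol, 2α-OTBS, 8β-OTES (10β-CH3, 7α-H) | C=C(C)[C@@H]1[C@H](O[Si](CC)(CC)CC)C[C@@]2(C)[C@@H](O)[C@@H](O[Si](C)(C)C(C)(C)C)C=C(C)[C@@]2(O)[C@H]1O | intermediate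
23 | C12 9-borabicyclo[3.3.1]nonan-9-yl adduct of 22 (drawn with free hydroxyls; C11 epimers) | CC(CB1C2CCCC1CCC2)[C@@H]1[C@H](O[Si](CC)(CC)CC)C[C@@]3(C)[C@@H](O)[C@@H](O[Si](C)(C)C(C)(C)C)C=C(C)[C@@]3(O)[C@H]1O | intermediate (not isolated)
24 | cis-fused eudesm-3-ene-1α,5β,6α,12-tetraol, 2α-OTBS, 8β-OTES (C11 epimers) | CC(CO)[C@@H]1[C@H](O[Si](CC)(CC)CC)C[C@@]2(C)[C@@H](O)[C@@H](O[Si](C)(C)C(C)(C)C)C=C(C)[C@@]2(O)[C@H]1O | intermediate
25 | 6α,12-lactol of 24 (C11 and C12 epimers) | CC1C(O)O[C@H]2[C@H]1[C@H](O[Si](CC)(CC)CC)C[C@@]3(C)[C@@H](O)[C@@H](O[Si](C)(C)C(C)(C)C)C=C(C)[C@@]23O | intermediate (not isolated)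
26 | cis-fused 1α,5β-dihydroxy-2α-OTBS-8β-OTES-eudesm-3-en-6α,12-olide (trans lactone, C11 epimers) | CC1C(=O)O[C@H]2[C@H]1[C@H](O[Si](CC)(CC)CC)C[C@@]3(C)[C@@H](O)[C@@H](O[Si](C)(C)C(C)(C)C)C=C(C)[C@@]23O | intermediate
27 | trilithium lactone enolate 1,5-dialkoxide of 26 | [Li+].[Li+].[Li+].CC1=C([O-])O[C@H]2[C@H]1[C@H](O[Si](CC)(CC)CC)C[C@@]3(C)[C@@H]([O-])[C@@H](O[Si](C)(C)C(C)(C)C)C=C(C)[C@@]23[O-] | intermediate (not isolated)
28 | 11α-phenylseleno-11β-methyl derivative of 26 (1α,5β-diol) | C[C@@]1([Se]c4ccccc4)C(=O)O[C@H]2[C@H]1[C@H](O[Si](CC)(CC)CC)C[C@@]3(C)[C@@H](O)[C@@H](O[Si](C)(C)C(C)(C)C)C=C(C)[C@@]23O | intermediate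
29 | cis-fused eudesm-3-en-6α,12-olide: 1α-mesyloxy, 2α-OTBS, 5β-hydroxy, 8β-OTES, 10β-CH3, 11α-SePh, 11β-CH3 | C[C@@]1([Se]c4ccccc4)C(=O)O[C@H]2[C@H]1[C@H](O[Si](CC)(CC)CC)C[C@@]3(C)[C@@H](OS(C)(=O)=O)[C@@H](O[Si](C)(C)C(C)(C)C)C=C(C)[C@@]23O | intermediate
30 | potassium C5 alkoxide of 29 | [K+].C[C@@]1([Se]c4ccccc4)C(=O)O[C@H]2[C@H]1[C@H](O[Si](CC)(CC)CC)C[C@@]3(C)[C@@H](OS(C)(=O)=O)[C@@H](O[Si](C)(C)C(C)(C)C)C=C(C)[C@@]23[O-] | intermediate (not isolated)
31 | (1(10)Z,3Z)-5-oxo-2α-OTBS-8β-OTES-11α-phenylseleno-germacra-1(10),3-dien-6α,12-olide (2R) | C[C@@]1([Se]c3ccccc3)C(=O)O[C@H]2[C@H]1[C@H](O[Si](CC)(CC)CC)C/C(C)=C\[C@@H](O[Si](C)(C)C(C)(C)C)/C=C(/C)C2=O | intermediate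
32 | 8β-hydroxy analogue of 31 | C[C@@]1([Se]c3ccccc3)C(=O)O[C@H]2[C@H]1[C@H](O)C/C(C)=C\[C@@H](O[Si](C)(C)C(C)(C)C)/C=C(/C)C2=O | intermediate
33 | tiglic acid, (E)-2-methylbut-2-enoic acid | C/C=C(\C)C(=O)O | starting material
34 | tiglic 2,4,6-trichlorobenzoic anhydride | C/C=C(\C)C(=O)OC(=O)c1c(Cl)cc(Cl)cc1Cl | intermediate (not isolated)
35 | 8β-tigloyloxy analogue of 31 (C5 ketone, 2α-OTBS) | C[C@@]1([Se]c3ccccc3)C(=O)O[C@H]2[C@H]1[C@H](OC(=O)/C(C)=C/C)C/C(C)=C\[C@@H](O[Si](C)(C)C(C)(C)C)/C=C(/C)C2=O | intermediate
36 | 5β-hydroxy (5S) analogue of 35 | C[C@@]1([Se]c3ccccc3)C(=O)O[C@H]2[C@H]1[C@H](OC(=O)/C(C)=C/C)C/C(C)=C\[C@@H](O[Si](C)(C)C(C)(C)C)/C=C(/C)[C@@H]2O | intermediate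
37 | 2α,5β-dihydroxy-8β-tigloyloxy-11α-phenylseleno-germacra-1(10)Z,3Z-dien-6α,12-olide | C[C@@]1([Se]c3ccccc3)C(=O)O[C@H]2[C@H]1[C@H](OC(=O)/C(C)=C/C)C/C(C)=C\[C@@H](O)/C=C(/C)[C@@H]2O | intermediate
38 | selenoxide of 37 | C[C@@]1([Se](=O)c3ccccc3)C(=O)O[C@H]2[C@H]1[C@H](OC(=O)/C(C)=C/C)C/C(C)=C\[C@@H](O)/C=C(/C)[C@@H]2O | intermediate (not isolated)
39 | 2α,5β-dihydroxy-8β-tigloyloxy-germacra-1(10)Z,3Z,11(13)-trien-6α,12-olide | C=C1C(=O)O[C@H]2[C@H]1[C@H](OC(=O)/C(C)=C/C)C/C(C)=C\[C@@H](O)/C=C(/C)[C@@H]2O | intermediate
40 | CNP0230565.7, 5β-hydroxy-2-oxo-8β-tigloyloxy-germacra-1(10)Z,3Z,11(13)-trien-6α,12-olide | C=C1C(=O)O[C@H]2[C@H]1[C@H](OC(=O)/C(C)=C/C)C/C(C)=C\C(=O)/C=C(/C)[C@@H]2O | target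

## Step count and least certain steps

Total: 22 steps. Longest linear sequence: 18 steps (13 to 40 through steps 5–9 and 10–22); from 1 it is 17 steps.

Step 16 (key step). What may go wrong: a twisted ring A (the 2α-silyloxy group is 1,3 to C9) could slow the fragmentation enough for the alkoxide to start other reactions, and any excess alkoxide could enolise the product at C6 (loss of the trans lactone configuration) or at C2 (alkene migration). Fallback, from 29: the tertiary hydroxyl is silylated (TMSOTf, 2,6-lutidine) to the C5 trimethylsilyl ether F1, and the alkoxide is then released in low concentration by fluoride (CsF, 18-crown-6, THF, 0 °C), so that it fragments as it forms and no free strong base is ever present; this returns to the route at 31.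

Step 10. What may go wrong: proton transfer from the α-silyloxy aldehyde to the basic enolate (enolisation with loss of C2 configuration), 1,2-reduction of the enone, or retro-aldol of the hindered aldolate. Fallback, from 12: the enolate is trapped after the conjugate reduction (LiBH(s-Bu)3; TMSCl) as the silyl enol ether F2, which is combined with 18 in a Lewis-acid Mukaiyama aldol (BF3·OEt2, CH2Cl2, −78 °C) through an open transition state with no basic species; this returns at 20.

Step 11. What may go wrong: slow addition of the alkenylchromium species to the hindered ketone, with protodemetalation (loss of iodine without ring closure) taking over. Fallback, from 21: both hydroxyls are silylated (TMSCl, imidazole) to the bis-trimethylsilyl ether F3, halogen–lithium exchange (t-BuLi, Et2O/THF, −78 °C) gives an alkenyllithium that adds to the ketone to form the cyclised bis-silyl ether F4, and citric acid in methanol returns to the route at 22.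

Step 1. What may go wrong: competing reaction modes of singlet oxygen on 3 (ene-type oxygenation at the C5=C10 enol ether with silyl shift) and incomplete facial selectivity. Fallback, from 3: electrophilic γ-bromination with NBS (THF, −78 °C) gives trans-4-bromocarvone F5; displacement with CsOAc in DMF proceeds with inversion to cis-4-acetoxycarvone F6; K2CO3 in MeOH then gives 8 directly, which also makes the Mitsunobu step unnecessary.

Step 19. What may go wrong: poor facial selectivity, because the conformation of the ten-membered ketone is not fixed and substrate control may be weak. Fallback, from 35 to 36: reagent-controlled Corey–Bakshi–Shibata reduction with the (S)-2-methyl oxazaborolidine and catecholborane at −78 °C, in which the alkenyl C4 side acts as the large group; no new compound is made.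

Step 22. What may go wrong: over-oxidation, with the allylic C5 carbinol also oxidised. Fallback, from 35: the order of the redox steps is changed. The C2 silyl ether is removed (HF·pyridine) to give 2-hydroxy-5-ketone F7, MnO2 gives 2,5-dione F8, and NaBH4/CeCl3 (1 equiv, −78 °C) reduces the more electrophilic α-acyloxy ketone at C5 to give 2-oxo-5β-hydroxy selenide F9; the periodate step then returns to the route at 40.

## Further compounds

F1 | step 16 | C5 trimethylsilyl ether of 29 | C[C@@]1([Se]c4ccccc4)C(=O)O[C@H]2[C@H]1[C@H](O[Si](CC)(CC)CC)C[C@@]3(C)[C@@H](OS(C)(=O)=O)[C@@H](O[Si](C)(C)C(C)(C)C)C=C(C)[C@@]23O[Si](C)(C)C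
F2 | step 10 | trimethylsilyl enol ether of the reduced enone (C5–OSiMe3, C5=C10) | C[Si](C)(C)OC1=C(C)C[C@@H](O[Si](CC)(CC)CC)[C@@H](C(C)=C)[C@@H]1O[Si](C)(C)C
F3 | step 11 | 1,6-bis(trimethylsilyl) ether of 21 | O=C1[C@@H](O[Si](C)(C)C)[C@H](C(C)=C)[C@H](O[Si](CC)(CC)CC)C[C@@]1(C)[C@@H](O[Si](C)(C)C)[C@@H](O[Si](C)(C)C(C)(C)C)/C=C(/C)I
F4 | step 11 | 1,6-bis(trimethylsilyl) ether of 22 | C=C(C)[C@@H]1[C@H](O[Si](CC)(CC)CC)C[C@@]2(C)[C@@H](O[Si](C)(C)C)[C@@H](O[Si](C)(C)C(C)(C)C)C=C(C)[C@@]2(O)[C@H]1O[Si](C)(C)C
F5 | step 1 | trans-4-bromocarvone (8α-Br) | O=C1C(C)=C[C@H](Br)[C@@H](C(C)=C)C1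
F6 | step 1 | cis-4-acetoxycarvone (8β-OAc) | O=C1C(C)=C[C@@H](OC(C)=O)[C@@H](C(C)=C)C1
F0 | step 19 | none | none
F7 | step 22 | 2α-hydroxy-5-oxo-8β-tigloyloxy selenide | C[C@@]1([Se]c3ccccc3)C(=O)O[C@H]2[C@H]1[C@H](OC(=O)/C(C)=C/C)C/C(C)=C\[C@@H](O)/C=C(/C)C2=O
F8 | step 22 | 2,5-dioxo-8β-tigloyloxy selenide | C[C@@]1([Se]c3ccccc3)C(=O)O[C@H]2[C@H]1[C@H](OC(=O)/C(C)=C/C)C/C(C)=C\C(=O)/C=C(/C)C2=O
F9 | step 22 | 2-oxo-5β-hydroxy-8β-tigloyloxy selenide | C[C@@]1([Se]c3ccccc3)C(=O)O[C@H]2[C@H]1[C@H](OC(=O)/C(C)=C/C)C/C(C)=C\C(=O)/C=C(/C)[C@@H]2O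
A1 | alternative 1 | acyclic tetraenone with C7 vinyl and acrylate arm, C8 hydroxyl, Z,Z-dienone and C4 vinyl | C=C[C@H](C(=C)C(=O)OC)[C@H](O)C/C(C)=C\C(=O)/C=C(/C)C=C
A2 | alternative 1 | ten-membered all-Z trienone with C7 acrylate arm and C8 hydroxyl | C1/C(C)=C\C(=O)/C=C(/C)\C=C/[C@H](C(=C)C(=O)OC)[C@@H]1O
A3 | alternative 2 | cyclohexenone with quaternary C7 bearing the acetate arm and the C6/C5 acetonide chain ending in the Z C3 iodoalkene, C8 4-methoxybenzyl ether | COC(=O)C[C@@]1([C@@H]2OC(C)(C)O[C@H]2/C(C)=C\I)[C@H](OCc3ccc(OC)cc3)CC(C)=CC1=O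
A4 | alternative 2 | ten-membered Z,Z-dienone with C5/C6 acetonide, C7 acetate arm and C8 4-methoxybenzyl ether | COC(=O)C[C@@H]1[C@H](OCc3ccc(OC)cc3)C/C(C)=C\C(=O)/C=C(/C)[C@@H]2OC(C)(C)O[C@@H]12
A5 | alternative 3 | open-chain α-methylene lactone with Z C1 iodoalkene, Z C3 tributylstannyl alkene, C5 silyl ether and C8 tiglate | C=C1C(=O)O[C@H]([C@@H](O[Si](C)(C)C(C)(C)C)/C(C)=C\[Sn](CCCC)(CCCC)CCCC)[C@H]1[C@H](OC(=O)/C(C)=C/C)C/C(C)=C\I
A6 | alternative 3 | C5 tert-butyldimethylsilyl ether of the target | C=C1C(=O)O[C@H]2[C@H]1[C@H](OC(=O)/C(C)=C/C)C/C(C)=C\C(=O)/C=C(/C)[C@@H]2O[Si](C)(C)C(C)(C)C
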